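Numbering: C1 is the CH3‑bearing ring‑fusion carbon, C2/C3 the cyclopentane CH2 groups, C4 the carbinol, C5 the fusion CH, C6/C10 the ester carbons, C8=C9 the alkene. The cyclopentane is opened at C1–C2. With C4 as a ketone, this is the bond a Nazarov reaction makes: a cycloheptenyl β‑silylvinyl ketone (C2=C3–C4(=O)–C5=C1) closes by conrotatory 4π electrocyclisation, forming quaternary C1 and the hydroazulenone in one operation. It exploits the oxygenated C4 flanked by fusion carbon C5 and the fully substituted C1. A CBS‑derived silyloxy group at C10 fixes the sense of rotation. C1 then relays: isopropyl addition (C4), α‑face hydroboration of C5=C6, enone methylation at C8, reduction and Mitsunobu inversion with angelic acid at C10.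

Key step: step 6

Remark: β is the face of the C1 methyl group in the bicyclic compounds and α the opposite face (that of H‑5 in the target); 2‑methylcycloheptane‑1,3‑dione is made in step 1 on the assumption that it is not a stock chemical.

Step 1
Reactants: 1 cycloheptane-1,3-dione
Product: 2 2-methylcycloheptane-1,3-dione
Conditions: MeI, K2CO3, acetone, reflux
Reagents that add atoms: methyl iodide, CI
Why: C‑alkylation of the stabilised 1,3‑diketone enolate by the soft electrophile should put the methyl group on the carbon between the two carbonyl groups, the future C1.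

Step 2
Reactants: 2 2-methylcycloheptane-1,3-dione
Product: 3 2-methyl-3-oxocyclohept-1-en-1-yl trifluoromethanesulfonate
Conditions: Tf2O, pyridine, CH2Cl2, −78 °C to 0 °C
Reagents that add atoms: trifluoromethanesulfonic anhydride, O=S(=O)(OS(=O)(=O)C(F)(F)F)C(F)(F)F
Why: Enol triflate formation by O‑sulfonylation of the enol of the symmetrical diketone should give a single vinylogous triflate, the handle for acylation at the future C5.

Step 3
Reactants: 3 2-methyl-3-oxocyclohept-1-en-1-yl trifluoromethanesulfonate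
Product: 4 (3S)-3-hydroxy-2-methylcyclohept-1-en-1-yl trifluoromethanesulfonate
Conditions: (R)-2-methyl-CBS-oxazaborolidine (20 mol %), BH3·SMe2, CH2Cl2, −40 °C; MeOH
Reagents that add atoms: none
Why: Corey–Bakshi–Shibata reduction, in which the oxazaborolidine treats the fully substituted alkenyl flank as the large group and the ring CH2 as the small one, should deliver hydride to one carbonyl face and give the (S)-allylic alcohol (the future C10).

Step 4
Reactants: 4 (3S)-3-hydroxy-2-methylcyclohept-1-en-1-yl trifluoromethanesulfonate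
Product: 5 (3S)-3-(tert-butyldiphenylsilyloxy)-2-methylcyclohept-1-en-1-yl trifluoromethanesulfonate
Conditions: TBDPSCl, imidazole, DMAP (cat.), DMF, rt
Reagents that add atoms: tert-butyl(chloro)diphenylsilane, CC(C)(C)[Si](Cl)(c1ccccc1)c1ccccc1
Why: Silyl ether formation installs a bulky, Lewis‑acid‑tolerant group on the C10 oxygen that later shields one face of C1.

Step 5
Reactants: 5 (3S)-3-(tert-butyldiphenylsilyloxy)-2-methylcyclohept-1-en-1-yl trifluoromethanesulfonate; 6 (E)-tributyl[2-(trimethylsilyl)ethenyl]stannane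
Product: 7 (E)-1-[(3S)-3-(tert-butyldiphenylsilyloxy)-2-methylcyclohept-1-en-1-yl]-3-(trimethylsilyl)prop-2-en-1-one
Conditions: Pd(PPh3)4 (5 mol %), LiCl, CO (3 atm), THF, 60 °C
Reagents that add atoms: carbon monoxide, [C-]#[O+]; (E)-tributyl[2-(trimethylsilyl)ethenyl]stannane (6), C[Si](C)(C)/C=C/[Sn](CCCC)(CCCC)CCCC
Why: Carbonylative Stille coupling (oxidative addition of the vinyl triflate to zerovalent palladium, CO insertion, transmetalation with the vinylstannane) should give the cross‑conjugated β‑silyl dienone with the (E) geometry retained.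

Step 6
Reactants: 7 (E)-1-[(3S)-3-(tert-butyldiphenylsilyloxy)-2-methylcyclohept-1-en-1-yl]-3-(trimethylsilyl)prop-2-en-1-one
Product: 8 cis-fused hydroazulenone (C4 ketone; C2=C3; 1β-CH3; 5β-H; 10β-OTBDPS)
Conditions: FeCl3 (1.1 equiv), CH2Cl2, −30 °C to 0 °C; aqueous NaHCO3
Reagents that add atoms: none
Why: FeCl3 coordinates the C4 carbonyl of 7 to give a 3‑oxidopentadienyl cation (C2=C3–C4–C5=C1) that undergoes thermal conrotatory 4π electrocyclisation, forming the C1–C2 bond and a 2‑oxidocyclopentenyl cation whose positive end C3 is β to silicon; loss of the trimethylsilyl group then fixes the alkene at C2=C3 and the dienolate is protonated at C5 on work‑up. The closest known reaction type is the silicon‑directed Nazarov cyclisation of cycloalkenyl β‑silylvinyl ketones. The cyclopentane ring is closed in a 4π‑conrotatory (formally 5‑endo‑trig) mode and no other ring is formed. The new quaternary stereocentre C1 is controlled by the C10 silyloxy group, which allylic strain with the C1 methyl group holds pseudo‑axial so that it blocks its own face and C2 bonds to C1 anti to it (CH3 and OSi cis, both β); C5 should be protonated from the β face to give the cis fusion, a centre that step 7 removes. The step needs torquoselectivity and control of the alkene position: the first rests on the C10 stereocentre set in step 3, the second on the β‑silicon effect.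

Step 7
Reactants: 8 cis-fused hydroazulenone (C4 ketone; C2=C3; 1β-CH3; 5β-H; 10β-OTBDPS)
Product: 10 cross-conjugated dienone (C4 ketone; C2=C3; C5=C6; 1β-CH3; 10β-OTBDPS), via silyl dienol ether 9 (not isolated)
Conditions: LDA, TMSCl, THF, −78 °C; then Pd(OAc)2 (10 mol %), O2 (1 atm), DMSO, rt
Reagents that add atoms: none
Why: Deprotonation at the only enolisable position (C5) and silylation give the 2‑silyloxycyclopentadiene, whose Saegusa–Ito oxidation (palladation at C5, β‑hydride loss from C6, the only β‑hydrogen available) should give the dienone and erase the C5 stereocentre.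

Step 8
Reactants: 10 cross-conjugated dienone (C4 ketone; C2=C3; C5=C6; 1β-CH3; 10β-OTBDPS)
Product: 11 exocyclic enone (C4 ketone; C5=C6; C2 and C3 CH2; 1β-CH3; 10β-OTBDPS)
Conditions: RhCl(PPh3)3 (5 mol %), H2 (1 atm), benzene, rt
Reagents that add atoms: none
Why: Homogeneous hydrogenation with RhCl(PPh3)3 should saturate only the cis‑disubstituted C2=C3 bond and leave the trisubstituted C5=C6 enone, the selectivity established for cross‑conjugated 1,4‑dien‑3‑ones.

Step 9
Reactants: 11 exocyclic enone (C4 ketone; C5=C6; C2 and C3 CH2; 1β-CH3; 10β-OTBDPS)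
Product: 12 tertiary allylic alcohol (4β-OH; 4α-isopropyl; C5=C6; 1β-CH3; 10β-OTBDPS)
Conditions: CeCl3, iPrMgCl, THF, −78 °C to 0 °C
Reagents that add atoms: isopropylmagnesium chloride, CC(C)[Mg]Cl
Why: The organocerium reagent (Imamoto addition) should add 1,2 to the hindered enone without enolisation, from the α face opposite the pseudo‑axial C1 methyl group that sits 1,3 to C4, setting 4β‑OH and 4α‑isopropyl.

Step 10
Reactants: 12 tertiary allylic alcohol (4β-OH; 4α-isopropyl; C5=C6; 1β-CH3; 10β-OTBDPS)
Product: 13 trans-fused diol (4β-OH; 5α-H; 6α-OH; 1β-CH3; 10β-OTBDPS)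
Conditions: BH3·THF, THF, 0 °C to rt; then NaOH, H2O2, 0 °C
Reagents that add atoms: hydrogen peroxide, OO
Why: Hydroboration–oxidation adds H and B syn and anti‑Markovnikov to C5=C6 from the α face, opposite the axial C1 methyl group and the borate formed on the 4β oxygen (the face preference of 5‑ene steroids), and oxidation with retention should give 5α‑H and 6α‑OH, that is the trans ring fusion.

Step 11
Reactants: 13 trans-fused diol (4β-OH; 5α-H; 6α-OH; 1β-CH3; 10β-OTBDPS); 14 4-methoxybenzoyl chloride
Product: 15 6α-(4-methoxybenzoate) of 13 (4β-OH free; 10β-OTBDPS)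
Conditions: 4-MeOC6H4COCl, Et3N, DMAP (cat.), CH2Cl2, 0 °C to rt
Reagents that add atoms: 4-methoxybenzoyl chloride (14), COc1ccc(cc1)C(Cl)=O
Why: DMAP‑catalysed acylation should esterify the secondary 6α alcohol only, because the tertiary C4 alcohol is too hindered to react.

Step 12
Reactants: 15 6α-(4-methoxybenzoate) of 13 (4β-OH free; 10β-OTBDPS)
Product: 16 4β,10β-diol 6α-(4-methoxybenzoate)
Conditions: HF·pyridine, THF, rt
Reagents that add atoms: none
Why: Fluoride‑mediated desilylation under buffered acidic conditions should free the C10 alcohol without touching the aryl ester or the tertiary alcohol.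

Step 13
Reactants: 16 4β,10β-diol 6α-(4-methoxybenzoate)
Product: 18 C8=C9 enone (10-oxo; 4β-OH; 6α-anisoate), via C10 ketone 17 (not isolated)
Conditions: IBX (4 equiv), DMSO/fluorobenzene, 70 °C
Reagents that add atoms: none
Why: IBX oxidises the secondary alcohol to the C10 ketone and then dehydrogenates it (Nicolaou IBX dehydrogenation) on the only enolisable side, C9–C8, because C1 is quaternary, while the tertiary alcohol and the ester are inert.

Step 14
Reactants: 18 C8=C9 enone (10-oxo; 4β-OH; 6α-anisoate)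
Product: 20 8-methyl C8=C9 enone (10-oxo; 4β-OH; 6α-anisoate), via α-phenylselanyl ketone 19 (not isolated)
Conditions: Me2CuLi (3 equiv), Et2O, −78 °C; PhSeBr, −78 °C; then H2O2, pyridine, CH2Cl2, 0 °C
Reagents that add atoms: lithium dimethylcuprate, [Li+].C[Cu-]C
Why: Conjugate addition of the Gilman cuprate puts the methyl group on C8, selenenylation of the enolate at C9 trans to it and selenoxide syn‑elimination (Reich) restore the C8=C9 bond, so that no stereocentre made here survives.

Step 15
Reactants: 20 8-methyl C8=C9 enone (10-oxo; 4β-OH; 6α-anisoate)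
Product: 21 10β-allylic alcohol (C10 epimer of the target alcohol; 6α-anisoate)
Conditions: NaBH4, CeCl3·7H2O, MeOH, −40 °C
Reagents that add atoms: none
Why: Luche 1,2‑reduction should deliver hydride to C10 from the α face, anti to the pseudo‑axial methyl group on the neighbouring quaternary C1, giving the equatorial 10β alcohol with (S) configuration.

Step 16
Reactants: 21 10β-allylic alcohol (C10 epimer of the target alcohol; 6α-anisoate); 22 angelic acid
Product: 23 target compound CNP0168729.1
Conditions: PPh3, DIAD, toluene, 0 °C to rt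
Reagents that add atoms: angelic acid (22), C/C=C(/C)C(=O)O
Why: Mitsunobu esterification: the oxyphosphonium salt of the allylic 10β alcohol should be displaced by angelate with inversion (SN2, axial entry on the α face) to give the 10α (R) ester, the tertiary C4 alcohol cannot be activated, and the phosphine is consumed by the azodicarboxylate before it can isomerise the (Z) acid.

Compound list
1 | cycloheptane-1,3-dione | O=C1CCCCC(=O)C1 | starting material
2 | 2-methylcycloheptane-1,3-dione | CC1C(=O)CCCCC1=O | intermediate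
3 | 2-methyl-3-oxocyclohept-1-en-1-yl trifluoromethanesulfonate | CC1=C(OS(=O)(=O)C(F)(F)F)CCCCC1=O | intermediate
4 | (3S)-3-hydroxy-2-methylcyclohept-1-en-1-yl trifluoromethanesulfonate | O[C@H]1CCCCC(OS(=O)(=O)C(F)(F)F)=C1C | intermediate
5 | (3S)-3-(tert-butyldiphenylsilyloxy)-2-methylcyclohept-1-en-1-yl trifluoromethanesulfonate | CC(C)(C)[Si](c1ccccc1)(c1ccccc1)O[C@H]1CCCCC(OS(=O)(=O)C(F)(F)F)=C1C | intermediate
6 | (E)-tributyl[2-(trimethylsilyl)ethenyl]stannane | C[Si](C)(C)/C=C/[Sn](CCCC)(CCCC)CCCC | starting material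
7 | (E)-1-[(3S)-3-(tert-butyldiphenylsilyloxy)-2-methylcyclohept-1-en-1-yl]-3-(trimethylsilyl)prop-2-en-1-one | CC(C)(C)[Si](c1ccccc1)(c1ccccc1)O[C@H]1CCCCC(C(=O)/C=C/[Si](C)(C)C)=C1C | intermediate
8 | cis-fused hydroazulenone: C4 ketone, C2=C3, 1β-CH3, 5β-H, 10β-OTBDPS | CC(C)(C)[Si](c1ccccc1)(c1ccccc1)O[C@H]1CCCC[C@H]2[C@]1(C)C=CC2=O | intermediate
9 | silyl dienol ether: C2=C3, C4(OSiMe3)=C5, 1β-CH3, 10β-OTBDPS | CC(C)(C)[Si](c1ccccc1)(c1ccccc1)O[C@H]1CCCCC=2[C@]1(C)C=CC=2O[Si](C)(C)C | intermediate (not isolated)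
10 | cross-conjugated dienone: C4 ketone, C2=C3, C5=C6, 1β-CH3, 10β-OTBDPS | CC(C)(C)[Si](c1ccccc1)(c1ccccc1)O[C@H]1CCCC=C2[C@]1(C)C=CC2=O | intermediate
11 | exocyclic enone: C4 ketone, C5=C6, 1β-CH3, 10β-OTBDPS | CC(C)(C)[Si](c1ccccc1)(c1ccccc1)O[C@H]1CCCC=C2[C@]1(C)CCC2=O | intermediate
12 | tertiary allylic alcohol: 4β-OH, 4α-isopropyl, C5=C6, 1β-CH3, 10β-OTBDPS | CC(C)(C)[Si](c1ccccc1)(c1ccccc1)O[C@H]1CCCC=C2[C@]1(C)CC[C@@]2(O)C(C)C | intermediate
13 | trans-fused diol: 4β-OH, 4α-isopropyl, 5α-H, 6α-OH, 1β-CH3, 10β-OTBDPS | CC(C)(C)[Si](c1ccccc1)(c1ccccc1)O[C@H]1CCC[C@H](O)[C@@H]2[C@]1(C)CC[C@@]2(O)C(C)C | intermediate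
14 | 4-methoxybenzoyl chloride | COc1ccc(cc1)C(Cl)=O | starting material
15 | 6α-(4-methoxybenzoate) of 13: 4β-OH free, 10β-OTBDPS | CC(C)(C)[Si](c1ccccc1)(c1ccccc1)O[C@H]1CCC[C@H](OC(=O)c3ccc(OC)cc3)[C@@H]2[C@]1(C)CC[C@@]2(O)C(C)C | intermediate
16 | 4β,10β-diol 6α-(4-methoxybenzoate), C7–C9 saturated | O[C@H]1CCC[C@H](OC(=O)c3ccc(OC)cc3)[C@@H]2[C@]1(C)CC[C@@]2(O)C(C)C | intermediate
17 | C10 ketone: 4β-OH, 6α-anisoate, C7–C9 saturated | O=C1CCC[C@H](OC(=O)c3ccc(OC)cc3)[C@@H]2[C@]1(C)CC[C@@]2(O)C(C)C | intermediate (not isolated)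
18 | C8=C9 enone: 10-oxo, 4β-OH, 6α-anisoate | O=C1C=CC[C@H](OC(=O)c3ccc(OC)cc3)[C@@H]2[C@]1(C)CC[C@@]2(O)C(C)C | intermediate
19 | α-phenylselanyl ketone: 10-oxo, 9α-SePh, 8β-CH3 (drawn as the expected trans adduct; both centres are lost in the same step) | O=C1[C@H]([Se]c4ccccc4)[C@@H](C)C[C@H](OC(=O)c3ccc(OC)cc3)[C@@H]2[C@]1(C)CC[C@@]2(O)C(C)C | intermediate (not isolated)
20 | 8-methyl C8=C9 enone: 10-oxo, 4β-OH, 6α-anisoate | O=C1C=C(C)C[C@H](OC(=O)c3ccc(OC)cc3)[C@@H]2[C@]1(C)CC[C@@]2(O)C(C)C | intermediate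
21 | 10β-allylic alcohol (10S), C10 epimer of the target alcohol, 6α-anisoate | O[C@H]1C=C(C)C[C@H](OC(=O)c3ccc(OC)cc3)[C@@H]2[C@]1(C)CC[C@@]2(O)C(C)C | intermediate
22 | angelic acid, (Z)-2-methylbut-2-enoic acid | C/C=C(/C)C(=O)O | starting material
23 | CNP0168729.1: 10α-angeloyloxy-6α-(4-methoxybenzoyloxy)-4β-hydroxydauc-8-ene, (1S,4R,5S,6S,10R) in the numbering used here | C/C=C(/C)C(=O)O[C@@H]1C=C(C)C[C@H](OC(=O)c2ccc(OC)cc2)[C@@H]2[C@]1(C)CC[C@@]2(O)C(C)C | target

Total step count: 16. Longest linear sequence: 16 steps, from cycloheptane-1,3-dione (1).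

Steps most likely to fail

Step 6. The stoichiometric Lewis acid may cleave or ionise the allylic silyl ether before ring closure, and a weak preference for one sense of conrotation would give a mixture at C1. The fallback sets out from 5 and comes back at 8. Sonogashira coupling of triflate 5 with prop-2-ynyl acetate (Pd(PPh3)2Cl2, CuI, iPr2NH, THF) should give the enynyl acetate F1. Catalytic AuCl(PPh3)/AgSbF6 in CH2Cl2 at rt should then trigger a [3,3] acetoxy shift to the allenyl acetate, Nazarov closure of C1–C2 under neutral conditions and a 1,2‑hydride shift, giving the cyclopentadienyl acetate F2. K2CO3 in MeOH cleaves the enol acetate to 8.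

Step 10. The 4α‑isopropyl group may steer the borane to the β face, which would give the cis‑fused 6β alcohol. The fallback sets out from 11 and comes back at 15. Conjugate borylation of enone 11 (B2pin2, CuCl, NaOtBu, Xantphos, MeOH, THF) should place boron on C6 from the α face, and brief treatment with DBU lets C5 settle trans to it, giving the β-boryl ketone F3. Oxidation with NaBO3 gives the β-hydroxy ketone F4, and acylation with 14 gives the β-anisoyloxy ketone F5. Addition of iPrMgCl/CeCl3 to the C4 ketone from the α face then gives 15.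

Step 16. The angeloyl group may lose its (Z) geometry through reversible phosphine addition, and the hindered allylic oxyphosphonium salt may react by SN2' displacement or elimination. The fallback sets out from 21 and comes back at 23. Mitsunobu inversion with the stronger, non‑isomerisable chloroacetic acid (PPh3, DIAD, toluene) should give the 10α-chloroacetate F6. K2CO3 in MeOH at 0 °C removes the chloroacetate selectively to give the 10α-alcohol F7. Yamaguchi esterification with 22 (2,4,6‑trichlorobenzoyl chloride, Et3N, toluene, 80 °C, no phosphine present) then gives 23.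

Further compounds
F1 | step 6 | 3-[(3S)-3-(tert-butyldiphenylsilyloxy)-2-methylcyclohept-1-en-1-yl]prop-2-yn-1-yl acetate | CC(C)(C)[Si](c1ccccc1)(c1ccccc1)O[C@H]1CCCCC(C#CCOC(C)=O)=C1C
F2 | step 6 | cyclopentadienyl acetate: C2=C3, C4(OAc)=C5, 1β-CH3, 10β-OTBDPS | CC(C)(C)[Si](c1ccccc1)(c1ccccc1)O[C@H]1CCCCC=2[C@]1(C)C=CC=2OC(C)=O
F3 | step 10 | trans-fused β-boryl ketone: C4 ketone, 5α-H, 6α-Bpin, 1β-CH3, 10β-OTBDPS | CC(C)(C)[Si](c1ccccc1)(c1ccccc1)O[C@H]1CCC[C@H](B3OC(C)(C)C(C)(C)O3)[C@@H]2[C@]1(C)CCC2=O
F4 | step 10 | trans-fused β-hydroxy ketone: C4 ketone, 5α-H, 6α-OH, 1β-CH3, 10β-OTBDPS | CC(C)(C)[Si](c1ccccc1)(c1ccccc1)O[C@H]1CCC[C@H](O)[C@@H]2[C@]1(C)CCC2=O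
F5 | step 10 | trans-fused β-anisoyloxy ketone: C4 ketone, 5α-H, 6α-(4-methoxybenzoate), 1β-CH3, 10β-OTBDPS | CC(C)(C)[Si](c1ccccc1)(c1ccccc1)O[C@H]1CCC[C@H](OC(=O)c3ccc(OC)cc3)[C@@H]2[C@]1(C)CCC2=O
F6 | step 16 | 10α-chloroacetate of the 6α-anisoate 4β-ol | O=C(CCl)O[C@@H]1C=C(C)C[C@H](OC(=O)c3ccc(OC)cc3)[C@@H]2[C@]1(C)CC[C@@]2(O)C(C)C
F7 | step 16 | 10α-alcohol (10R), 6α-anisoate, 4β-OH | O[C@@H]1C=C(C)C[C@H](OC(=O)c3ccc(OC)cc3)[C@@H]2[C@]1(C)CC[C@@]2(O)C(C)C
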